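## Analysis of the target

The target (24) is the 3-hydroxy-4-methoxybenzoate of a cis-fused bicyclo[5.4.0]undecene diol of the himachalane type. The atom numbering used throughout is: C1 and C6 are the ring-fusion CH carbons; ring A is the cyclohexene C1–C2=C3(CH3)–C4(O-acyl)–C5H2–C6; ring B is the seven-membered ring C6–C7(CH3)(OH)–C8H2–C9H2–C10H2–C11(CH3)2–C1. There are four stereocentres, (1S,4R,6R,7S) in this numbering. H-1 and H-6 are cis. At C7 the methyl group lies on the face of H-6 and the hydroxyl on the side of C5. The C4 ester oxygen lies on the same face of ring A as H-1 and H-6. The sensitive groups are the tertiary carbinol (E1 loss of water, and it can bridge to a C4 carbonyl), the secondary allylic ester (ionisation, allylic transposition) and the free phenol. The synthesis is hard for three reasons: the quaternary C11 sits next to the stereogenic C1 inside a seven-membered ring; the cis fusion is expected to be the less stable arrangement once C7 is a ketone; and a single enantiomer must be made without resident chirality. The strategy rests on the pattern of ring B: a three-carbon unit C9–C10–C11 ending in CMe2 is joined to a four-carbon unit C8–C7–C6–C1 that carries oxygen on its second carbon and whose C6–C1 bond belongs to ring A. This is the pattern of a 2-methylpropenyl carbenoid combined with a 2-silyloxy diene whose inner alkene lies in ring A.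

## Retrosynthetic reasoning

**C4–O ester bond (24 to 22 and 23).** The aryl ester and its phenol would not survive the organometallic and reductive steps, so the acyl group is attached last. The bond is made with inversion, because hydride addition to the ring A enone is expected to put the hydroxyl on the ring B side, which is the C4 epimer of what the target needs. The forward reaction must couple the carboxyl group of 23 in the presence of its phenol and invert C4 of 22.

**C4–H bond (22 to 21).** The carbinol is traced to the 2-methyl enone 21. The C4 stereocentre then follows from the shape of the cis-fused bicycle. The forward reduction has to be 1,2 and come from the face of the ring-fusion hydrogens.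

**C2=C3 alkene (21 to 19 by way of 20, and 19 to 18).** The enone is taken back to the saturated 3-methyl ketone and its dioxolane. The C3 methyl is carried from the arene, so that thermodynamic enolisation points to C3 and no late regioselective methylation is needed. This is why the methylated aldehyde 1 is chosen. The forward steps are ketal hydrolysis and a regioselective dehydrogenation.

**C7–CH3 bond (18 to 17).** The tertiary carbinol is cut to the C7 ketone, which is what the key step leaves behind in masked form. The methyl group is added while C4 is still a ketal, so that the two carbonyls are never free together and C6 is locked before acid is used. The forward addition must be non-basic and come from the face of H-6.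

**C6–H bond (17 to 16).** The ring-fusion hydrogen is introduced by protonation of the C6=C7 enol ether. The forward step has to be kinetic, on the face remote from C11, because the cis ketone is not expected to be the thermodynamic one.

**C9–carboxyl bond (16 to 14, 13 and 12).** The ester on C9 is the price of the carbenoid and has no place in the target. It is removed by alkene reduction, ester cleavage and radical decarboxylation while the enol ether still masks C7 and protects C6 from epimerisation.

**C8–C9 and C1–C11 (12 to 7 and 10 through 11): the key disconnection.** Both bonds that tie the three-carbon unit into ring B are cut. This takes out the seven-membered ring, the quaternary C11 and the C1 stereocentre in one operation. It leaves ring A as a preformed six-membered ring and delivers the C7 oxygen as an enol ether. Cutting elsewhere in ring B would give no comparable simplification, since only this pair maps onto a carbenoid and a diene. The forward reaction must cyclopropanate C7=C8 with the two alkenyl groups cis, under control of the chiral catalyst of step 8, and then carry out the [3,3] shift.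

**Diene 7 and diazo ester 10 (7 to 5, 4, 3, 2 and 1; 10 to 9 and 8).** Ring A of 7 is an arene in disguise. The anisole oxygen of 1 becomes the C4 oxygen, the aryl methyl becomes the C3 methyl, and the benzylic carbon and its added methyl become C7 and C8. Dissolving-metal reduction places the ring alkene at C1=C6 and the masked carbonyl 1,3 to the side chain. Diazo ester 10 comes from acid 8 by esterification and diazo transfer.

## Alternatives that were turned down

**Alternative 1:** Ring B is disconnected at C10–C11 and C6–C7. Ring A then already carries a cyclopropane spanning C1, C6 and C11 (an enone-activated cyclopropane from the carene pool), and a methyl-substituted furan supplies C7–C10 and the C7 methyl.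
- Forward key step: a Lewis acid opens the C6–C11 bond. The tertiary cation at C11 and the C6 enolate add in turn to the two α-positions of the furan and give the oxygen-bridged tricyclic enone A1.
- For it: C1 comes from the chiral pool, and one step brings in all fifteen skeletal carbons, the quaternary C11, C6 and the tertiary C7–O bond.
- Against it: in A1 the ring A carbonyl sits on C5 and the alkene is C3=C4, whereas the target needs oxygen on C4 and the alkene at C2=C3, so an oxygen transposition with alkene shift is required. The ether bridge must be cut at the secondary C10–O bond while the tertiary C7–O bond survives. That bond is β to the C5 carbonyl and prone to retro-Michael opening, so the required selectivity runs against intrinsic reactivity. C8=C9 must also be reduced, and the facial course of a stepwise cationic annulation is not assured.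
- Comparison: this plan is stronger on early step economy and needs no asymmetric catalyst. The chosen strategy instead places both oxygens on the correct carbons from the start (C4 from the arene, C7 from the enol ether) and needs no regioselective ether scission.

**Alternative 2:** C1–C6 and C4–C5 are disconnected, so both rings come from an open-chain trienone.
- Forward key step: an intramolecular Diels–Alder reaction. A vinyl ketone (C5=C6, carbonyl C7) at the end of a five-carbon tether adds across an (E,E)-1-acetoxy-2-methyl diene (C1 to C4) and gives the cis-fused keto acetate A2, the C4 epimer of the target series.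
- For it: after the cycloaddition the C2=C3 alkene, the C3 methyl, the C4 oxygen and the C7 carbonyl are all in place with three stereocentres related. Only methyl addition, deacetylation and inversion would remain.
- Against it: the tether closes a seven-membered ring, which is entropically slow and invites polymerisation of the vinyl ketone and the dienyl acetate at the temperatures needed. The diene terminus C1 carries the quaternary C11. The endo/exo course, and with it the ring fusion and the C4 relationship, depends on tether conformation. C6 is epimerisable next to the ketone. Absolute configuration would need an enantioselective catalyst for a one-point-binding enone in this ring size, or a resolution.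
- Comparison: on step count this plan is the stronger one. The chosen strategy offers absolute control from a catalyst family whose behaviour in this reaction class is established, closes ring B by a strain-driven rearrangement and not by a slow medium-ring cyclisation, and uses stable precursors.

**Alternative 3:** C1–C6 is disconnected in ring A by a ring contraction, and ring B is left open.
- Forward key step: the silyl ketene acetal of a six-membered lactone (ester oxygen on C3, acyl carbon C7) undergoes an Ireland–Claisen rearrangement through a boat. C6 bonds to C1 as C3–O breaks, which forms ring A with the C2=C3 alkene and leaves C7 as a carboxylic acid, giving acid A3 with C1, C4 and C6 set.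
- For it: chirality transfer in lactone-contracting Claisen rearrangements is reliable because the ring enforces the boat. The C4 oxygen is set directly in the target sense, with no reduction and inversion to predict. The alkene and its methyl arrive in place.
- Against it: the lactone needs a tertiary allylic C3–O stereocentre and a geometrically defined C1=C2 alkene bearing the neopentyl-type chain, which means a long linear preparation. The new C1–C6 bond must form next to the quaternary C11. Ring B still has to be closed at C7–C8 while the C7 carbinol is created, which is a seven-membered closure with a further quaternary stereocentre.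
- Comparison: this plan is stronger in the certainty of the C4 configuration and of the relative stereochemistry of ring A. The chosen strategy is much shorter overall, because ring B and C1 come from one catalytic step and ring A is bought as an arene.

Key step: step 8

Assumption: the sense of induction is taken from the benchmark of this catalyst family (Rh2(S-DOSP)4 gives the (1R,2S)-cyclopropane from styrene and methyl phenyldiazoacetate); transposed to 7 and 10 this calls for Rh2(S-DOSP)4, and the mirror-image catalyst would be used without other change if the sense proved opposite.

Assumption: 3-methoxy-4-methylbenzaldehyde (1) is taken as a catalogue compound.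

## Route

Step 1
Reactants: 1 3-methoxy-4-methylbenzaldehyde
Product: 2 1-(3-methoxy-4-methylphenyl)ethan-1-ol (racemic)
Conditions: MeMgBr, THF, 0 °C; aq. NH4Cl
Reagents that add atoms: methylmagnesium bromide, C[Mg]Br
Why: Grignard addition to an aryl aldehyde; the carbinol carbon becomes C7 and the new methyl C8, and the racemic carbinol centre is removed in step 4.

Step 2
Reactants: 2 1-(3-methoxy-4-methylphenyl)ethan-1-ol
Product: 3 1-(5-methoxy-4-methylcyclohexa-1,4-dien-1-yl)ethan-1-ol
Conditions: Li, NH3(l), THF, −78 °C; then t-BuOH, −78 → −33 °C; NH4Cl
Reagents that add atoms: none
Why: Birch reduction; the two hydrogens go to the unsubstituted, mutually para ring carbons (future C2 and C5), so methoxy, methyl and side chain stay on sp2 carbons. The carbinol is present as its lithium alkoxide before the proton source is added and should therefore resist benzylic C–O cleavage.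

Step 3
Reactants: 3 1-(5-methoxy-4-methylcyclohexa-1,4-dien-1-yl)ethan-1-ol
Product: 4 1-(10-methyl-1,4-dioxaspiro[4.5]dec-7-en-7-yl)ethan-1-ol (mixture of diastereomers)
Conditions: HOCH2CH2OH, PPTS (cat.), CH2Cl2, rt
Reagents that add atoms: ethylene glycol, OCCO
Why: Acid-catalysed ketalisation of the methyl enol ether through the oxocarbenium ion formed by C-protonation at C3; mild acid should leave the C1=C6 alkene out of conjugation. The new C3 centre forms without control, which is harmless because C3 becomes sp2 again in step 15.

Step 4
Reactants: 4 1-(10-methyl-1,4-dioxaspiro[4.5]dec-7-en-7-yl)ethan-1-ol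
Product: 5 1-(10-methyl-1,4-dioxaspiro[4.5]dec-7-en-7-yl)ethan-1-one (racemic at C3)
Conditions: MnO2 (activated), CH2Cl2, rt
Reagents that add atoms: none
Why: Selective oxidation of a secondary allylic alcohol to the enone under neutral conditions that spare the ketal; both carbinol epimers converge.

Step 5
Reactants: 5 1-(10-methyl-1,4-dioxaspiro[4.5]dec-7-en-7-yl)ethan-1-one
Product: 7 tert-butyldimethyl{[1-(10-methyl-1,4-dioxaspiro[4.5]dec-7-en-7-yl)ethenyl]oxy}silane (racemic 2-silyloxy diene), via lithium enolate 6 (not isolated)
Conditions: LDA, THF, −78 °C; then TBSCl, HMPA, −78 °C → rt
Reagents that add atoms: tert-butyldimethylsilyl chloride, CC(C)(C)[Si](C)(C)Cl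
Why: Kinetic deprotonation of the acetyl methyl gives the cross-conjugated enolate, and O-silylation gives the 2-silyloxy diene (silyl enol ether formation); the ketal is inert to the amide base.

Step 6
Reactants: 8 4-methylpent-3-enoic acid
Product: 9 methyl 4-methylpent-3-enoate
Conditions: MeI, K2CO3, DMF, rt
Reagents that add atoms: iodomethane, CI
Why: O-Alkylation of the carboxylate; acid-catalysed esterification is avoided because this acid lactonises readily under protic acid.

Step 7
Reactants: 9 methyl 4-methylpent-3-enoate
Product: 10 methyl 2-diazo-4-methylpent-3-enoate
Conditions: p-ABSA, DBU, MeCN, 0 °C; used at once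
Reagents that add atoms: 4-acetamidobenzenesulfonyl azide, CC(=O)Nc1ccc(cc1)S(=O)(=O)N=[N+]=[N-]
Why: Regitz diazo transfer to the CH2 group activated by both the ester and the alkene, the standard access to vinyldiazoacetates from β,γ-unsaturated esters.

Step 8
Reactants: 7 tert-butyldimethyl{[1-(10-methyl-1,4-dioxaspiro[4.5]dec-7-en-7-yl)ethenyl]oxy}silane; 10 methyl 2-diazo-4-methylpent-3-enoate
Product: 12 bicyclic cycloheptadiene ester (methyl ester on C9, C9=C10, C6=C7 TBS enol ether, C4 dioxolane, C3 methyl, C1 configured as in the target; two C3 epimers), via cis-divinylcyclopropane 11 (not isolated)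
Conditions: Rh2(S-DOSP)4 (2 mol %), pentane, −78 °C → rt, slow addition of 10 (1.5 equiv); then PhMe, 80–110 °C
Reagents that add atoms: none
Why: The dirhodium catalyst decomposes 10 to a donor/acceptor vinylcarbenoid, whose carbene carbon (C9) cyclopropanates the C7=C8 silyl enol ether of 7 with the 2-methylpropenyl group cis to the cyclohexenyl arm (11); the fully substituted vinyl terminus blocks vinylogous attack. On warming, 11 rearranges as a cis-divinylcyclopropane through a boat transition state: the C7–C9 bond breaks as C11 bonds to C1, while C8–C9, made in the cyclopropanation, stays. Ring B therefore closes by [3,3]-sigmatropic ring expansion of the three-membered ring, a formal (4+3) annulation of the diene C8=C7–C6=C1 with the C9–C10–C11 unit. The closest known reaction type is the tandem cyclopropanation/Cope rearrangement of vinyldiazoacetates with dienes, 2-silyloxy dienes included, under dirhodium tetraprolinate catalysis. C1 is the only stereocentre created that survives in 12: the catalyst sets the configuration of 11, and the boat geometry, in which the ring alkene can offer only one face to C11, passes it on to C1 stereospecifically. The step needs chemoselectivity for C7=C8 over the trisubstituted ring alkene and the allylic and acetal C–H bonds, which the nucleophilic, open enol ether terminus and the bulk of the carbenoid should secure, and cis selectivity, which follows from the preference of the carbenoid donor group to lie cis to the conjugating alkene substituent. Heating is planned because the methyl group that points inward on C11 slows the Cope step; the racemic C3 centre of 7 is remote and gives 12 as two C3 epimers that converge later.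

Step 9
Reactants: 12 bicyclic cycloheptadiene ester
Product: 13 saturated C9 methyl ester with the C6=C7 TBS enol ether retained (C3 and C9 epimers)
Conditions: H2 (1 atm), 10% Pd/C, EtOAc, rt
Reagents that add atoms: none
Why: Heterogeneous hydrogenation of the conjugated trisubstituted C9=C10 alkene; the tetrasubstituted silyl enol ether should not be reduced, and the C9 configuration is of no consequence because C9 becomes CH2 in step 11.

Step 10
Reactants: 13 saturated C9 methyl ester
Product: 14 C9 carboxylic acid with the C6=C7 TBS enol ether and C4 dioxolane retained
Conditions: Me3SnOH, ClCH2CH2Cl, 80 °C; cold 0.05 M HCl wash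
Reagents that add atoms: trimethyltin hydroxide, C[Sn](C)(C)O
Why: Neutral ester hydrolysis by the tin hydroxide, chosen because aqueous alkali could attack the silyl enol ether; ketal and enol ether should be retained.

Step 11
Reactants: 14 C9 carboxylic acid
Product: 16 C6=C7 TBS enol ether of the bicyclic C4 ketal with C8–C10 as CH2 groups, via Barton ester 15 (not isolated)
Conditions: DCC, N-hydroxypyridine-2-thione, DMAP (cat.), CH2Cl2, dark, rt; then t-BuSH, PhH, hν (tungsten lamp), rt
Reagents that add atoms: none
Why: Barton reductive decarboxylation; the thiohydroxamate ester fragments in a radical chain to the secondary C9 radical, which takes hydrogen from the thiol. The neutral conditions keep the enol ether that still masks C7 and shields C6.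

Step 12
Reactants: 16 C6=C7 TBS enol ether
Product: 17 cis-fused C7 ketone with the C4 dioxolane, (1S,6R) in the local numbering
Conditions: TBAF, AcOH, THF, −78 → −20 °C
Reagents that add atoms: none
Why: Fluoride desilylation in the presence of a proton source; the enolate is protonated at C6 kinetically on the face remote from the C11 gem-dimethyl group, which is the face of H-1 and gives the cis ring fusion. Buffered, cold conditions are chosen because the trans-fused ketone is expected to be favoured at equilibrium.

Step 13
Reactants: 17 cis-fused C7 ketone
Product: 18 C7 tertiary carbinol with the C4 dioxolane, (1S,6R,7S)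
Conditions: MeLi, CeCl3 (anhydrous), THF, −78 °C
Reagents that add atoms: methyllithium, [Li]C
Why: 1,2-Addition of a non-basic organocerium reagent, which should not enolise C6, to the exposed convex face of the cis-fused ketone (the face of H-6); this places the methyl syn to H-6 and the hydroxyl on the side of C5, as the target requires.

Step 14
Reactants: 18 C7 tertiary carbinol with the C4 dioxolane
Product: 19 C4 ketone with C3 methyl and C7 tertiary carbinol, (1S,6R,7S)
Conditions: PPTS, acetone/H2O, 60 °C
Reagents that add atoms: water, O
Why: Mild acid hydrolysis of the dioxolane that should not dehydrate the tertiary carbinol; the C3 methyl can equilibrate next to the carbonyl, and either epimer serves.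

Step 15
Reactants: 19 C4 ketone
Product: 20 C3=C4 trimethylsilyl enol ether carrying the C7 trimethylsilyl ether
Conditions: TMSCl, NaI, Et3N, MeCN, rt
Reagents that add atoms: chlorotrimethylsilane, C[Si](C)(C)Cl
Why: Enol silylation by iodotrimethylsilane formed in the flask, under equilibrating conditions, gives the more substituted C3=C4 silyl enol ether because the methyl group directs enolisation. The excess reagent also caps the tertiary hydroxyl, which keeps it from adding to the C4 carbonyl.

Step 16
Reactants: 20 bis-silylated enol ether
Product: 21 ring A 3-methyl-2-en-4-one with free C7 carbinol, (1S,6R,7S)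
Conditions: Pd(OAc)2 (1.1 equiv), MeCN, rt; then citric acid, MeOH, 0 °C
Reagents that add atoms: none
Why: Saegusa–Ito oxidation; the palladium enolate at C3 loses a β-hydrogen from C2 to give the endocyclic 2-methyl enone, and any exocyclic isomer should move into the ring under the palladium hydride. Mild methanolysis then frees the tertiary alcohol.

Step 17
Reactants: 21 ring A enone
Product: 22 allylic alcohol, C4 epimer of the target carbinol, (1S,4S,6R,7S)
Conditions: NaBH4, CeCl3·7H2O, MeOH, −78 °C
Reagents that add atoms: none
Why: Luche 1,2-reduction; hydride is expected from the convex face (that of H-1 and H-6) because the C7 carbinol carbon shields the other face of C4. This gives the hydroxyl cis to C7, the epimer needed for an invertive esterification.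

Step 18
Reactants: 22 allylic alcohol; 23 3-hydroxy-4-methoxybenzoic acid (isovanillic acid)
Product: 24 target, (1S,4R,6R,7S)
Conditions: PPh3, DIAD, THF, 0 °C → rt
Reagents that add atoms: none
Why: Mitsunobu esterification with inversion at C4; the carboxyl group of 23 is far more acidic than its phenol and is the pronucleophile, so phenolic acids couple at the carboxyl group without protection. The tertiary alcohol does not react.

## Compound list

1 | 3-methoxy-4-methylbenzaldehyde | COc1cc(C=O)ccc1C | starting material
2 | 1-(3-methoxy-4-methylphenyl)ethan-1-ol (racemic) | CC(O)c1ccc(C)c(OC)c1 | intermediate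
3 | 1-(5-methoxy-4-methylcyclohexa-1,4-dien-1-yl)ethan-1-ol | CC(O)C1=CCC(C)=C(OC)C1 | intermediate
4 | 1-(10-methyl-1,4-dioxaspiro[4.5]dec-7-en-7-yl)ethan-1-ol (diastereomer mixture) | CC(O)C1=CCC(C)C2(C1)OCCO2 | intermediate
5 | 1-(10-methyl-1,4-dioxaspiro[4.5]dec-7-en-7-yl)ethan-1-one (racemic) | CC(=O)C1=CCC(C)C2(C1)OCCO2 | intermediate
6 | lithium 1-(10-methyl-1,4-dioxaspiro[4.5]dec-7-en-7-yl)ethen-1-olate (not isolated) | [Li+].C=C([O-])C1=CCC(C)C2(C1)OCCO2 | intermediate
7 | tert-butyldimethyl{[1-(10-methyl-1,4-dioxaspiro[4.5]dec-7-en-7-yl)ethenyl]oxy}silane (racemic) | C=C(O[Si](C)(C)C(C)(C)C)C1=CCC(C)C2(C1)OCCO2 | intermediate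
8 | 4-methylpent-3-enoic acid | CC(C)=CCC(=O)O | starting material
9 | methyl 4-methylpent-3-enoate | COC(=O)CC=C(C)C | intermediate
10 | methyl 2-diazo-4-methylpent-3-enoate | COC(=O)C(=[N+]=[N-])C=C(C)C | intermediate
11 | methyl 2-(tert-butyldimethylsilyloxy)-2-(10-methyl-1,4-dioxaspiro[4.5]dec-7-en-7-yl)-1-(2-methylprop-1-enyl)cyclopropane-1-carboxylate, alkenyl groups cis (not isolated; C3 epimers) | COC(=O)[C@]1(C=C(C)C)C[C@@]1(O[Si](C)(C)C(C)(C)C)C1=CCC(C)C2(C1)OCCO2 | intermediate
12 | bicyclic cycloheptadiene ester: C9 methyl ester, C9=C10, C6=C7 TBS enol ether, C4 dioxolane, C3 methyl (C3 epimers), C1 as in the target | COC(=O)C1=CC(C)(C)[C@H]2CC(C)C3(OCCO3)CC2=C(O[Si](C)(C)C(C)(C)C)C1 | intermediate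
13 | saturated C9 methyl ester, C6=C7 TBS enol ether (C3 and C9 epimers) | COC(=O)C1CC(C)(C)[C@H]2CC(C)C3(OCCO3)CC2=C(O[Si](C)(C)C(C)(C)C)C1 | intermediate
14 | C9 carboxylic acid, C6=C7 TBS enol ether (C3 and C9 epimers) | OC(=O)C1CC(C)(C)[C@H]2CC(C)C3(OCCO3)CC2=C(O[Si](C)(C)C(C)(C)C)C1 | intermediate
15 | Barton ester of 14, the O-acyl derivative of N-hydroxypyridine-2-thione (not isolated) | S=C1C=CC=CN1OC(=O)C1CC(C)(C)[C@H]2CC(C)C3(OCCO3)CC2=C(O[Si](C)(C)C(C)(C)C)C1 | intermediate
16 | C6=C7 TBS enol ether of the bicyclic C4 ketal, C8–C10 as CH2 (C3 epimers) | C1CC(C)(C)[C@H]2CC(C)C3(OCCO3)CC2=C(O[Si](C)(C)C(C)(C)C)C1 | intermediate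
17 | cis-fused C7 ketone with C4 dioxolane, (1S,6R) (C3 epimers) | CC1C2(OCCO2)C[C@@H]3[C@H](C1)C(C)(C)CCCC3=O | intermediate
18 | C7 tertiary carbinol with C4 dioxolane, (1S,6R,7S) (C3 epimers) | CC1C2(OCCO2)C[C@@H]3[C@H](C1)C(C)(C)CCC[C@]3(C)O | intermediate
19 | C4 ketone with C3 methyl and C7 carbinol, (1S,6R,7S) (C3 epimers) | CC1C(=O)C[C@@H]2[C@H](C1)C(C)(C)CCC[C@]2(C)O | intermediate
20 | C3=C4 trimethylsilyl enol ether with C7 trimethylsilyl ether | CC1=C(O[Si](C)(C)C)C[C@@H]2[C@H](C1)C(C)(C)CCC[C@]2(C)O[Si](C)(C)C | intermediate
21 | ring A 3-methyl-2-en-4-one with C7 carbinol, (1S,6R,7S) | O=C1C[C@@H]2[C@H](C=C1C)C(C)(C)CCC[C@]2(C)O | intermediate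
22 | allylic diol, C4 epimer of the target carbinol, (1S,4S,6R,7S) | O[C@H]1C[C@@H]2[C@H](C=C1C)C(C)(C)CCC[C@]2(C)O | intermediate
23 | 3-hydroxy-4-methoxybenzoic acid (isovanillic acid) | COc1ccc(C(=O)O)cc1O | starting material
24 | target, C4 isovanillate of the (1S,4R,6R,7S) diol | COc1ccc(C(=O)O[C@@H]2C[C@@H]3[C@H](C=C2C)C(C)(C)CCC[C@]3(C)O)cc1O | target

## Step count and least certain steps

Total step count: 18. Longest linear sequence: 16 steps (steps 1–5 and 8–18); steps 6 and 7 prepare the diazo ester and acid 23 enters in step 18.

**Step 8 (key step).** The cyclopropane 11 carries a donor (silyloxy on C7) and an acceptor (ester on C9) on adjacent carbons, and the inward methyl retards the boat Cope. Heterolytic opening of the C7–C9 bond can therefore compete with the [3,3] shift, which would erode enantiomeric purity and divert material to five-membered-ring isomers. The carbenoid may also add with the silyloxy group, not the cyclohexenyl arm, cis to its vinyl group. Fallback, setting out from 4 and returning at 17: the C7 oxygen is moved out of the key step. Dehydration of 4 (Burgess reagent) should give the oxygen-free diene 7-ethenyl-10-methyl-1,4-dioxaspiro[4.5]dec-7-ene F1. With 10 and the same catalyst its monosubstituted terminal alkene is cyclopropanated to the non-polarised cis-divinylcyclopropane F2, which can be heated without heterolysis to the cycloheptadiene ester F3. Conjugate reduction of the enoate (Mg, MeOH) should give the saturated ester F4, and tin hydroxide cleavage the acid F5. Barton decarboxylation through the thiohydroxamate ester F6 should give the ring-fusion alkene F7. Hydroboration–oxidation (BH3·THF; NaOH, H2O2) adds hydrogen to C6 and hydroxyl to C7 from the face remote from C11 and gives the C7 carbinol F8, and Dess–Martin oxidation returns 17.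

**Step 12.** The most likely failure is equilibration of C6 through the enol under the fluoride conditions or on work-up, drifting to the trans-fused ketone in which both ring B bonds are equatorial on ring A. Fallback, from 16 back to 17: the ring-fusion hydrogen is delivered by hydroboration and not by protonation. CsF and PhNTf2 in DME should convert 16 into the enol triflate F9. Reduction with Pd(OAc)2, PPh3, Bu3N and HCO2H should give the alkene F7, which is taken through the C7 carbinol F8 to 17 as above. No enolisable ketone is then exposed to base.

**Step 13.** The methyl nucleophile may attack from the ring A side, giving the C7 epimer, or the hindered ketone may enolise and return unchanged.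

**Step 17.** Hydride may come from the ring B side of C4 if the bicycle adopts the conformer with C7 equatorial on ring A, or may partly add 1,4. Fallback, from 21 back to 22: reagent control replaces substrate control. Reduction with the (R)-Me-CBS oxazaborolidine and BH3·SMe2 places the hydride on the face that gives the 4S carbinol 22 directly; no new compound is formed.

**Step 18.** The allylic oxyphosphonium ion may ionise, which would cause loss of stereospecificity, allylic transposition or elimination to a diene, and the phenol may compete as a second acidic nucleophile. Fallback, from 21 to 24: the inversion is removed from the route. Reduction of 21 with the (S)-Me-CBS oxazaborolidine should give the 4R allylic alcohol F10, which already has the target configuration at C4. 3-Acetoxy-4-methoxybenzoic acid F11 is made from 23 with Ac2O and pyridine. Acylation of F10 with F11 under DCC and DMAP proceeds with retention and gives the O-acetyl derivative of the target F12. Pyrrolidine in CH2Cl2 at 0 °C removes the aryl acetate selectively and gives 24.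

## Further compounds

F1 | step 8 | 7-ethenyl-10-methyl-1,4-dioxaspiro[4.5]dec-7-ene | C=CC1=CCC(C)C2(C1)OCCO2
F2 | step 8 | methyl 2-(10-methyl-1,4-dioxaspiro[4.5]dec-7-en-7-yl)-1-(2-methylprop-1-enyl)cyclopropane-1-carboxylate, alkenyl groups cis | COC(=O)[C@]1(C=C(C)C)C[C@H]1C1=CCC(C)C2(C1)OCCO2
F3 | step 8 | cycloheptadiene ester without C7 oxygen (C9 methyl ester, C9=C10, C6=C7) | COC(=O)C1=CC(C)(C)[C@H]2CC(C)C3(OCCO3)CC2=CC1
F4 | step 8 | saturated C9 methyl ester with C6=C7 alkene | COC(=O)C1CC(C)(C)[C@H]2CC(C)C3(OCCO3)CC2=CC1
F5 | step 8 | C9 carboxylic acid with C6=C7 alkene | OC(=O)C1CC(C)(C)[C@H]2CC(C)C3(OCCO3)CC2=CC1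
F6 | step 8 | Barton ester of F5 | S=C1C=CC=CN1OC(=O)C1CC(C)(C)[C@H]2CC(C)C3(OCCO3)CC2=CC1
F7 | step 8 | bicyclic C6=C7 alkene with C4 dioxolane | C1CC(C)(C)[C@H]2CC(C)C3(OCCO3)CC2=CC1
F8 | step 8 | cis-fused C7 secondary carbinol with C4 dioxolane (C7 configuration immaterial) | CC1C2(OCCO2)C[C@@H]3[C@H](C1)C(C)(C)CCCC3O
F9 | step 12 | C6=C7 enol triflate of the bicyclic C4 ketal | C1CC(C)(C)[C@H]2CC(C)C3(OCCO3)CC2=C(OS(=O)(=O)C(F)(F)F)C1
F0 | step 17 | none | none
F10 | step 18 | 4R allylic diol (C4 epimer of 22) | O[C@@H]1C[C@@H]2[C@H](C=C1C)C(C)(C)CCC[C@]2(C)O
F11 | step 18 | 3-acetoxy-4-methoxybenzoic acid | CC(=O)Oc1cc(C(=O)O)ccc1OC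
F12 | step 18 | O-acetyl derivative of the target | COc1ccc(C(=O)O[C@@H]2C[C@@H]3[C@H](C=C2C)C(C)(C)CCC[C@]3(C)O)cc1OC(C)=O
A1 | alternative 1 | oxygen-bridged tricyclic enone | CC1=CC(=O)[C@@H]2[C@H](C1)C(C)(C)[C@H]3C=C[C@]2(C)O3
A2 | alternative 2 | cis-fused bicyclic keto acetate | CC(=O)O[C@H]1C[C@@H]2[C@H](C=C1C)C(C)(C)CCCC2=O
A3 | alternative 3 | ring A carboxylic acid with silyl ether and PMB-protected side chain | CC(C)(C)[Si](C)(C)O[C@@H]1C[C@@H](C(=O)O)[C@H](C=C1C)C(C)(C)CCCOCc2ccc(OC)cc2
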